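**Plan**
- Retrosynthesis first cuts the ketone at its bond to the 2,4-dihydroxyphenyl ring (aryl-metal plus arylacetaldehyde, then oxidation), leaving the other ring with a two-carbon arm.
- That ring carries, in order around the benzene ring, C–OH, C–CH2R, C–OMe, C–prenyl, C–OMe and C–H, with oxygen on alternating carbons. It is cut at the C(OH)–C(CH2R) and C(OMe)–C(prenyl) bonds into a 3-methoxy-2-prenylcyclobutenone (C=O becomes C–OH, the vinylogous-ester OMe stays) and a 1-methoxyalkyne (its OMe carbon ends next to the prenyl carbon).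
- Forward: cyclobutenone 7 (ketene/ethoxyacetylene [2+2], hydrolysis, O-methylation) and ynol ether 11 (methoxyacetylide alkylation) are heated to build the pentasubstituted ring in one step; the arm is then oxidised and joined to the resorcinol ring.
- Phenols travel as allyl ethers and are freed last with Pd(0), because acid would endanger the prenyl group and could cyclodehydrate the o-hydroxybenzyl ketone to a 2-arylbenzofuran.
- Stereochemistry: none to set; the stereocentres that appear in 5, 13 and 24 are racemic and are erased again.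

Key step: step 6

Assumption: licoriphenone has no stereocentre and no stereogenic double bond, so "single enantiomer" is read as the one achiral structure given. "Prenyl" below means 3-methylbut-2-en-1-yl.

**Step 1**
Reactants: 1 5-methylhex-4-enoic acid
Product: 2 5-methylhex-4-enoyl chloride
Conditions: (COCl)2, DMF (cat.), CH2Cl2, 0 °C → rt; concentrate
Reagents that add atoms: oxalyl chloride, O=C(Cl)C(=O)Cl
Why: Vilsmeier-catalysed acid chloride formation with only gaseous by-products, mild enough that the trisubstituted alkene should survive.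

**Step 2**
Reactants: 2 5-methylhex-4-enoyl chloride; 3 ethoxyacetylene
Product: 5 3-ethoxy-4-(3-methylbut-2-en-1-yl)cyclobut-2-en-1-one (racemic), via prenylketene 4 (not isolated)
Conditions: Et3N, 3 (2 equiv), Et2O, rt, slow addition of 2
Reagents that add atoms: none
Why: Dehydrochlorination gives the monoalkylketene, which the electron-rich ynol ether traps in a regioselective thermal ketene–alkyne [2+2] cycloaddition (alkyne CH to the ketene carbonyl carbon); the ring stereocentre is racemic and disappears in step 3.

**Step 3**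
Reactants: 5 3-ethoxy-4-(3-methylbut-2-en-1-yl)cyclobut-2-en-1-one
Product: 6 3-hydroxy-2-(3-methylbut-2-en-1-yl)cyclobut-2-en-1-one
Conditions: 1 M aq. HCl, THF, 0 °C → rt
Reagents that add atoms: water, O
Why: Acid-catalysed hydrolysis of the strained vinylogous ester (addition–elimination at C3) gives the 2-substituted cyclobutane-1,3-dione, which should rest as the tetrasubstituted enol, and cold dilute acid should spare the prenyl alkene.

**Step 4**
Reactants: 6 3-hydroxy-2-(3-methylbut-2-en-1-yl)cyclobut-2-en-1-one
Product: 7 3-methoxy-2-(3-methylbut-2-en-1-yl)cyclobut-2-en-1-one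
Conditions: TMSCHN2, MeOH–PhMe (1:4), 0 °C → rt
Reagents that add atoms: trimethylsilyldiazomethane, C[Si](C)(C)C=[N+]=[N-]
Why: O-Methylation of a strongly acidic enol (vinylogous acid) by diazomethane-type alkylation; the two oxygens of the enolised 2-substituted dione are equivalent, so the favoured enol can give only the 3-methoxy-2-prenyl isomer.

**Step 5**
Reactants: 8 chloroacetaldehyde dimethyl acetal; 9 tert-butyl(2-iodoethoxy)dimethylsilane
Product: 11 tert-butyl[(4-methoxybut-3-yn-1-yl)oxy]dimethylsilane, via lithium methoxyacetylide 10 (not isolated)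
Conditions: LiNEt2 (3.1 equiv, from n-BuLi/Et2NH), THF, 0 °C; then 9, DMPU, −20 °C → rt
Reagents that add atoms: none
Why: Three equivalents of amide base effect double β-elimination (MeOH, then HCl) and deprotonation to the alkoxyacetylide, which undergoes SN2 C-alkylation with the primary iodide in the dipolar cosolvent.

**Step 6**
Reactants: 7 3-methoxy-2-(3-methylbut-2-en-1-yl)cyclobut-2-en-1-one; 11 tert-butyl[(4-methoxybut-3-yn-1-yl)oxy]dimethylsilane
Product: 16 2-[2-(tert-butyldimethylsilyloxy)ethyl]-3,5-dimethoxy-4-(3-methylbut-2-en-1-yl)phenol, via vinylketene 12 (not isolated), via vinylcyclobutenone 13 (not isolated), via dienylketene 14 (not isolated), via cyclohexadienone 15 (not isolated)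
Conditions: 11 (1.5 equiv), PhMe (0.5 M), 80 → 120 °C, sealed tube, Ar
Reagents that add atoms: none
Why: Heat opens 7 by 4π electrocyclic cleavage of its C1–C4 bond to vinylketene 12, whose ketene C=C adds ynol ether 11 in a [2+2] cycloaddition to give 4-vinylcyclobutenone 13; a second 4π opening gives dienylketene 14, which closes to dienone 15 and tautomerises to phenol 16. The closest known reaction type is the Danheiser benzannulation of cyclobutenones with alkoxyalkynes, the same pathway by which 1-alkoxyalkynes pass through 3-alkoxycyclobutenones to 3,5-dialkoxyphenols on heating. The only ring formed is the benzene ring, closed by a thermally allowed disrotatory 6π electrocyclisation (ketene carbon to the terminal CH2) after the [2+2] step has made the two new σ-bonds C(OH)–C(CH2CH2OTBS) and C(OMe)–C(prenyl). No stereocentre is created in 16; the quaternary carbon of 13 is racemic and vanishes on ring opening, and reversible opening of 13 should funnel material into the dienylketene geometry that has ketene and methoxyvinyl groups cis and can cyclise. The selectivity needed is the regiochemistry of the ketene–alkyne union, secured by the polarisation of 11: the oxygen lone pair makes the alkyl-bearing alkyne carbon nucleophilic, so it bonds to the electrophilic ketene carbon (the future C–OH) while the methoxy-bearing carbon bonds to the prenyl-bearing carbon. A methyl ynol ether is used because it cannot fragment by retro-ene loss of an alkene at this temperature, and the methoxy group of 7 arrives as the second, already differentiated methyl ether.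

**Step 7**
Reactants: 16 2-[2-(tert-butyldimethylsilyloxy)ethyl]-3,5-dimethoxy-4-(3-methylbut-2-en-1-yl)phenol
Product: 17 tert-butyl{2-[6-(allyloxy)-2,4-dimethoxy-3-(3-methylbut-2-en-1-yl)phenyl]ethoxy}dimethylsilane
Conditions: allyl bromide, K2CO3, acetone, 55 °C
Reagents that add atoms: allyl bromide, C=CCBr
Why: Williamson etherification of the phenoxide installs a protecting group that can later be removed by Pd(0) without acid.

**Step 8**
Reactants: 17 tert-butyl{2-[6-(allyloxy)-2,4-dimethoxy-3-(3-methylbut-2-en-1-yl)phenyl]ethoxy}dimethylsilane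
Product: 18 2-[6-(allyloxy)-2,4-dimethoxy-3-(3-methylbut-2-en-1-yl)phenyl]ethan-1-ol
Conditions: TBAF, THF, 0 °C → rt
Reagents that add atoms: none
Why: Fluoride-induced desilylation of a primary TBS ether, to which the allyl ether, methyl ethers and prenyl group are inert.

**Step 9**
Reactants: 18 2-[6-(allyloxy)-2,4-dimethoxy-3-(3-methylbut-2-en-1-yl)phenyl]ethan-1-ol
Product: 19 2-[6-(allyloxy)-2,4-dimethoxy-3-(3-methylbut-2-en-1-yl)phenyl]acetaldehyde
Conditions: Dess–Martin periodinane, CH2Cl2, 0 °C → rt; used crude
Reagents that add atoms: none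
Why: Dess–Martin oxidation stops at the aldehyde under non-basic conditions that should not enolise the sensitive arylacetaldehyde or touch the alkenes.

**Step 10**
Reactants: 20 4-bromoresorcinol
Product: 21 2,4-bis(allyloxy)-1-bromobenzene
Conditions: allyl bromide (2.5 equiv), K2CO3, acetone, 55 °C
Reagents that add atoms: allyl bromide, C=CCBr
Why: Twofold Williamson etherification gives an aryl bromide whose protecting groups tolerate halogen–metal exchange at low temperature.

**Step 11**
Reactants: 19 2-[6-(allyloxy)-2,4-dimethoxy-3-(3-methylbut-2-en-1-yl)phenyl]acetaldehyde; 21 2,4-bis(allyloxy)-1-bromobenzene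
Product: 24 1-[2,4-bis(allyloxy)phenyl]-2-[6-(allyloxy)-2,4-dimethoxy-3-(3-methylbut-2-en-1-yl)phenyl]ethan-1-ol (racemic), via aryllithium 22 (not isolated), via arylcerium 23 (not isolated)
Conditions: 21, n-BuLi, THF, −78 °C; CeCl3, −78 °C; then 19, −78 °C; aq. NH4Cl
Reagents that add atoms: none
Why: Bromine–lithium exchange followed by transmetalation to the weakly basic organocerium favours 1,2-addition over enolisation of the arylacetaldehyde; the carbinol centre forms racemic and is removed in step 12.

**Step 12**
Reactants: 24 1-[2,4-bis(allyloxy)phenyl]-2-[6-(allyloxy)-2,4-dimethoxy-3-(3-methylbut-2-en-1-yl)phenyl]ethan-1-ol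
Product: 25 1-[2,4-bis(allyloxy)phenyl]-2-[6-(allyloxy)-2,4-dimethoxy-3-(3-methylbut-2-en-1-yl)phenyl]ethan-1-one
Conditions: Dess–Martin periodinane, CH2Cl2, 0 °C → rt
Reagents that add atoms: none
Why: Dess–Martin oxidation of the benzylic secondary alcohol gives the deoxybenzoin without acid or base strong enough to affect the allyl ethers or the prenyl group.

**Step 13**
Reactants: 25 1-[2,4-bis(allyloxy)phenyl]-2-[6-(allyloxy)-2,4-dimethoxy-3-(3-methylbut-2-en-1-yl)phenyl]ethan-1-one
Product: 26 licoriphenone, 1-(2,4-dihydroxyphenyl)-2-[6-hydroxy-2,4-dimethoxy-3-(3-methylbut-2-en-1-yl)phenyl]ethan-1-one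
Conditions: Pd(PPh3)4 (cat.), morpholine (excess), THF, rt
Reagents that add atoms: none
Why: Pd(0) ionises the three aryl allyl ethers to π-allyl complexes that morpholine intercepts (Tsuji–Trost deallylation), freeing the phenols without acid, while the C-prenyl group is not an allylic electrophile and stays.

**Compound list**
1 | 5-methylhex-4-enoic acid | CC(C)=CCCC(=O)O | starting material
2 | 5-methylhex-4-enoyl chloride | CC(C)=CCCC(=O)Cl | intermediate
3 | ethoxyacetylene | CCOC#C | starting material
4 | prenylketene, 5-methylhexa-1,4-dien-1-one (formed in situ) | O=C=CCC=C(C)C | intermediate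
5 | 3-ethoxy-4-(3-methylbut-2-en-1-yl)cyclobut-2-en-1-one (racemic) | CCOC1=CC(=O)C1CC=C(C)C | intermediate
6 | 3-hydroxy-2-(3-methylbut-2-en-1-yl)cyclobut-2-en-1-one | O=C1CC(O)=C1CC=C(C)C | intermediate
7 | 3-methoxy-2-(3-methylbut-2-en-1-yl)cyclobut-2-en-1-one | O=C1CC(OC)=C1CC=C(C)C | intermediate
8 | chloroacetaldehyde dimethyl acetal | COC(CCl)OC | starting material
9 | tert-butyl(2-iodoethoxy)dimethylsilane | CC(C)(C)[Si](C)(C)OCCI | starting material
10 | lithium methoxyacetylide (formed in situ) | [Li]C#COC | intermediate
11 | tert-butyl[(4-methoxybut-3-yn-1-yl)oxy]dimethylsilane | COC#CCCO[Si](C)(C)C(C)(C)C | intermediate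
12 | vinylketene, 3-methoxy-2-(3-methylbut-2-en-1-yl)buta-1,3-dien-1-one (formed in situ) | C=C(OC)C(CC=C(C)C)=C=O | intermediate
13 | vinylcyclobutenone, 2-[2-(tert-butyldimethylsilyloxy)ethyl]-3-methoxy-4-(1-methoxyvinyl)-4-(3-methylbut-2-en-1-yl)cyclobut-2-en-1-one (racemic, formed in situ) | O=C1C(CCO[Si](C)(C)C(C)(C)C)=C(OC)C1(CC=C(C)C)C(OC)=C | intermediate
14 | dienylketene, 2-[2-(tert-butyldimethylsilyloxy)ethyl]-3,5-dimethoxy-4-(3-methylbut-2-en-1-yl)hexa-1,3,5-trien-1-one, ketene and methoxyvinyl groups cis across C3=C4 (formed in situ) | O=C=C(CCO[Si](C)(C)C(C)(C)C)/C(OC)=C(/CC=C(C)C)C(OC)=C | intermediate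
15 | cyclohexadienone, 2-[2-(tert-butyldimethylsilyloxy)ethyl]-3,5-dimethoxy-4-(3-methylbut-2-en-1-yl)cyclohexa-2,4-dien-1-one (formed in situ) | O=C1CC(OC)=C(CC=C(C)C)C(OC)=C1CCO[Si](C)(C)C(C)(C)C | intermediate
16 | 2-[2-(tert-butyldimethylsilyloxy)ethyl]-3,5-dimethoxy-4-(3-methylbut-2-en-1-yl)phenol | COc1cc(O)c(CCO[Si](C)(C)C(C)(C)C)c(OC)c1CC=C(C)C | intermediate
17 | tert-butyl{2-[6-(allyloxy)-2,4-dimethoxy-3-(3-methylbut-2-en-1-yl)phenyl]ethoxy}dimethylsilane | COc1cc(OCC=C)c(CCO[Si](C)(C)C(C)(C)C)c(OC)c1CC=C(C)C | intermediate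
18 | 2-[6-(allyloxy)-2,4-dimethoxy-3-(3-methylbut-2-en-1-yl)phenyl]ethan-1-ol | COc1cc(OCC=C)c(CCO)c(OC)c1CC=C(C)C | intermediate
19 | 2-[6-(allyloxy)-2,4-dimethoxy-3-(3-methylbut-2-en-1-yl)phenyl]acetaldehyde | COc1cc(OCC=C)c(CC=O)c(OC)c1CC=C(C)C | intermediate
20 | 4-bromoresorcinol (4-bromobenzene-1,3-diol) | Oc1ccc(Br)c(O)c1 | starting material
21 | 2,4-bis(allyloxy)-1-bromobenzene | C=CCOc1ccc(Br)c(OCC=C)c1 | intermediate
22 | aryllithium, [2,4-bis(allyloxy)phenyl]lithium (formed in situ) | [Li]c1ccc(OCC=C)cc1OCC=C | intermediate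
23 | arylcerium, [2,4-bis(allyloxy)phenyl]cerium dichloride (formed in situ) | Cl[Ce](Cl)c1ccc(OCC=C)cc1OCC=C | intermediate
24 | 1-[2,4-bis(allyloxy)phenyl]-2-[6-(allyloxy)-2,4-dimethoxy-3-(3-methylbut-2-en-1-yl)phenyl]ethan-1-ol (racemic) | COc1cc(OCC=C)c(CC(O)c2ccc(OCC=C)cc2OCC=C)c(OC)c1CC=C(C)C | intermediate
25 | 1-[2,4-bis(allyloxy)phenyl]-2-[6-(allyloxy)-2,4-dimethoxy-3-(3-methylbut-2-en-1-yl)phenyl]ethan-1-one | COc1cc(OCC=C)c(CC(=O)c2ccc(OCC=C)cc2OCC=C)c(OC)c1CC=C(C)C | intermediate
26 | licoriphenone | COc1cc(O)c(CC(=O)c2ccc(O)cc2O)c(OC)c1CC=C(C)C | target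

**Step count**
Total: 13 steps. Longest linear sequence: 11 steps (1, 2, 3, 4, 6, 7, 8, 9, 11, 12, 13, from acid 1); steps 5 and 10 are side branches.

**Steps most likely to fail**

Step 6. The donor-stabilised cyclobutenone 7 may open too slowly, so that the ynol ether decomposes first, or the hot ketene intermediates may be diverted by cycloaddition to the prenyl alkene or by acylating the product phenol. The fallback generates the same vinylketene 12 with light at room temperature. It sets out from acid chloride 2, which with MeNHOMe·HCl and Et3N would give N-methoxy-N,5-dimethylhex-4-enamide F1. Addition of 1-methoxyvinyllithium (methyl vinyl ether, t-BuLi) would give 2-methoxy-7-methylocta-1,6-dien-3-one F2. Detrifluoroacetylative diazo transfer (LiHMDS, CF3CO2CH2CF3; then MsN3, Et3N) would give 4-diazo-2-methoxy-7-methylocta-1,6-dien-3-one F3. Irradiation of F3 with 11 (photochemical Wolff rearrangement, then gentle warming) enters the same cascade and returns to the route at phenol 16.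

Step 11. Deprotonation of the arylacetaldehyde 19 at its benzylic α-position, or its self-aldol reaction, may outrun carbonyl addition. The fallback moves the electrophile to the amide oxidation level. It sets out from 19: Pinnick oxidation (NaClO2, NaH2PO4, large excess of 2-methyl-2-butene) would give [6-(allyloxy)-2,4-dimethoxy-3-(3-methylbut-2-en-1-yl)phenyl]acetic acid F4. Coupling with MeNHOMe·HCl (EDCI, base) would give the Weinreb amide 2-[6-(allyloxy)-2,4-dimethoxy-3-(3-methylbut-2-en-1-yl)phenyl]-N-methoxy-N-methylacetamide F5. Addition of aryllithium 22 at −78 °C should then give the ketone directly, returning to the route at 25 and making step 12 unnecessary.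

Step 5. E2 elimination of the β-silyloxy iodide 9 by the acetylide, or its N-alkylation by the diethylamine present, may take over from C-alkylation. The fallback takes the two-carbon unit from an epoxide instead. It sets out from 8, which with NaNH2 in liquid NH3 would give sodium methoxyacetylide F6. Opening of oxirane in the same medium would give 4-methoxybut-3-yn-1-ol F7. Silylation under basic conditions (TBSCl, Et3N, DMAP, CH2Cl2), so that the hydroxy ynol ether never meets acid, returns to the route at 11.

**Further compounds**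
F1 | step 6 | N-methoxy-N,5-dimethylhex-4-enamide | CC(C)=CCCC(=O)N(C)OC
F2 | step 6 | 2-methoxy-7-methylocta-1,6-dien-3-one | C=C(OC)C(=O)CCC=C(C)C
F3 | step 6 | 4-diazo-2-methoxy-7-methylocta-1,6-dien-3-one | C=C(OC)C(=O)C(=[N+]=[N-])CC=C(C)C
F4 | step 11 | [6-(allyloxy)-2,4-dimethoxy-3-(3-methylbut-2-en-1-yl)phenyl]acetic acid | COc1cc(OCC=C)c(CC(=O)O)c(OC)c1CC=C(C)C
F5 | step 11 | 2-[6-(allyloxy)-2,4-dimethoxy-3-(3-methylbut-2-en-1-yl)phenyl]-N-methoxy-N-methylacetamide | COc1cc(OCC=C)c(CC(=O)N(C)OC)c(OC)c1CC=C(C)C
F6 | step 5 | sodium methoxyacetylide | [Na+].[C-]#COC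
F7 | step 5 | 4-methoxybut-3-yn-1-ol | COC#CCCO
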